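You charged 1.20 equiv of first nucleophile on 0.050 M of starting material, and you asked for a quick number with the hunch that waiting loses target. Here is the problem as it stands.

| flask | starting material | first nucleophile | second nucleophile | remark | time |
|---|---|---|---|---|---|
| Thursday's | 0.050 M | 1.2 equiv | 0.50 equiv | the very flask that is asked about, followed so far |  |
| Friday's | 0.034 M | 1.2 equiv | 0.50 equiv | run made earlier |  |
| flask | 0.050 M | 1.20 equiv | 0.500 equiv |  | 25 min |

- Thursday's (time / min: target / %, starting material / %): 5.00: 40.6, 0.1; 10.0: 41.0, 0; 15.0: 40.5, 0; 20.0: 40.1, 0; 25.0: 39.4, 0
- Friday's (time / s: target / %, starting material / %): 10.0: 17.9, 72.3; 15.0: 24.7, 60.9; 30.0: 36.0, 37.0; 60.0: 42.5, 13.5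

(scatter of a reading: 0.5 percentage points)

- target, in percent of the starting material first charged, at 25 min
- which option adds most target ("none" when 2 percentage points or less is all one gets) (summer / midnight / winter / noon / none)
- target present, with what was taken out counted in, in percent of the starting material first charged, after summer
- target present, with what was taken out counted in, in percent of the starting material first charged, after midnight

- summer: at 25 min add starting material, 50.0% of the amount charged, then wait 50 min
- midnight: change nothing and wait 50 min more
- winter: at 25 min add first nucleophile, 50.0% of the amount charged, then wait 50 min
- noon: at 25 min take out 90% of the target then present, then wait 50 min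

- target taken out counts as made
- on the list of suspects stand: second nucleophile + intermediate -> other capture product; first nucleophile + intermediate -> target; 2 second nucleophile -> self-condensation product; starting material -> intermediate; first nucleophile + target -> over-reaction product
- additions bring no volume worth counting

Friday's run shows the fast phase. In 30.0 s, starting material falls by 23 percentage points but target rises by 6.5 points, less. Thursday's target moves by 1.2 points in 20.0 min, while two readings differ by about 0.71 points through scatter. That is a weak trend at best, so my own number is the mean of Thursday's readings, 40.3%.

I then keep a ledger. Each target costs one first nucleophile and each over-reaction product two, and over-reaction needs c(first nucleophile), so I read the flat stretch as c(first nucleophile) near nil, the limiting reagent. Target plus two times over-reaction product then equals the first nucleophile charged, all in percent of the starting material charged, which gives the ledger over-reaction share 39.8%. On that reading summer adds starting material with no first nucleophile to capture it. Winter adds first nucleophile worth 60.0% of the starting material charged, against a mean reading of 40.3% of target, and noon guards against a loss I don't see. I say none, and here I differ from the forecast.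

The forecast gives 39.6% (39% to 40.1%), 38.5% after summer, 36.6% after midnight, and noon: “Removing target preserves about 39.3%, roughly 2.7 points above waiting, so noon wins narrowly.”

The flask gives 40.3%, 40.3% after summer and 40.3% after midnight, and the best option is none. Noon changes target by 0 points and winter by −40 points.

    second nucleophile + intermediate → other capture product (k = 31.7 /M/s)
    first nucleophile + intermediate → target (k = 33.5 /M/s)
    2 second nucleophile → self-condensation product (k = 1.46 /M/s)
    starting material → intermediate (k = 0.0329 /s)
    first nucleophile + target → over-reaction product (k = 0.700 /M/s)

In this flask the ledger's 39.8%, a figure reckoned from scattered readings, stands beside over-reaction product at 39.8%, with first nucleophile at 0% after 25.0 min. Now take the neighbouring flask with 0.300 equiv of first nucleophile and the other charges unchanged. Its target is 26.8%, so the ledger gives over-reaction product 1.58%. That flask shows 1.58%, with first nucleophile at 0%, other capture product at 30.2% and intermediate at 41.4%.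

The numbers in the tables stem from a simulated flask on assumed constants; the scatter is artificial.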